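The runs were generated by integration on assumed constants.

| flask | starting material | temperature | remark | time |
|---|---|---|---|---|
| west | 0.18 M | 15 °C | run made earlier |  |
| south | 0.80 M | 40 °C | run made earlier |  |
| autumn | 0.50 M | 20 °C |  | 25 h |
| dusk | 0.15 M | 60 °C |  | 80 h |
- west (time / h: target / %, isomer of the product / %): 1.33: 0.7, 0; 2.00: 0.7, 0.8; 3.00: 1.6, 0.6; 5.00: 3.4, 0.8; 8.00: 6.5, 2.5; 12.0: 11.6, 4.5; 20.0: 20.3, 9.1
- south (time / h: target / %, isomer of the product / %): 0.333: 6.9, 4.5; 1.00: 14.4, 19.8; 2.00: 12.8, 40.5; 3.00: 10.9, 51.9; 4.00: 9.4, 57.3; 6.00: 10.0, 60.5; 8.00: 9.6, 60.9

(readings scatter by 0.3 percentage points)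
1. which one finishes higher in share of target in all that became target or isomer of the product ("neither" within 2 percentage points) (autumn / dusk / neither)
2. share of target in all that became target or isomer of the product, autumn
3. share of target in all that became target or isomer of the product, dusk
- in percentages every species weighs as the starting material in it: one idle adduct counts as two
- for target the idle adduct is counted in
- candidate steps: starting material -> intermediate; intermediate <-> target; intermediate <-> isomer of the product; starting material + target <-> idle adduct
- in an amount of target, one idle adduct counts as one target

- Target is what I want, but it can go back to intermediate and leave as isomer. So I follow the share of target in target plus isomer.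
- The south run ends at 9.6% target and 60.9% isomer, which gives 13.6%. I call this S, the end share: target over target plus isomer once both have stopped moving (thermodynamic control).
- Time: by hand, a longer run carries the share down towards its end share. The south run reads 60.5% at 0.333 h and S at 8.00 h.
- Temperature: by hand, heat speeds that drift. The west run, at 15 °C, still reads 69.0% at 20.0 h, well above S.
- Amount: by hand, target tied up as idle adduct may be sheltered from going back, so a richer charge could raise the share. The two runs change charge and temperature together, so they cannot show this apart.
- My reckoning: autumn, at 20 °C for 25 h, lies close to the west run, so I put it between S and the west reading, nearer the west reading. Dusk, at 60 °C for 80 h, is hotter than the south run, and I have no second end share, so I put it at S.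
- The forecast says autumn, with 60% for autumn and 16% for dusk, “near the south plateau, slightly higher with temperature”. Its dusk value stands 2.4 percentage points above my S.
- The simulation gives autumn 52.5% and dusk 6.36%, so autumn finishes higher.

    starting material → intermediate (k = 0.00110 min⁻¹, Ea = 106 kJ mol⁻¹)
    intermediate ⇌ target (K = 1.20, k = 0.00400 min⁻¹, Ea = 90.0 kJ mol⁻¹, ΔH = −50.0 kJ mol⁻¹)
    intermediate ⇌ isomer of the product (K = 3.00, k = 0.00140 min⁻¹, Ea = 104 kJ mol⁻¹, ΔH = −14.0 kJ mol⁻¹)
    starting material + target ⇌ idle adduct, settled at all times (K = 2.10 M⁻¹, ΔH = 1.00 kJ mol⁻¹)
    (constants at 20 °C)

- Dusk ends 7.2 points below S, and reading it ten times later changes nothing. Autumn, left until 250 h, reads 28.6%, above S, so neither flask, read late, stands at the S of the south run. In autumn at 25.0 h, the forward step from intermediate into target runs 2.9 times the forward step into isomer. That is a share of 74.4% in the forward flow out of intermediate, against 52.5% in the autumn flask.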